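**Retrosynthetic overview**

1. Decalin locants follow the octahydronaphthalene name (ring B = C1, C2, C3, C4, C4a, C8a; ring A = C4a, C5, C6, C7, C8, C8a). The aryl ether comes from a Mitsunobu union of bought umbelliferone with the C1 hydroxymethyl decalin; the C2 methyl from a C2 enol triflate (Stille); the 6-oxo-5,5-dimethyl unit from a C5=C6 methyl enol ether (cyclopropanation, acid opening).
2. Key disconnection, bond C4–C4a of ring B: the cis-decalin enolate comes from a 1-methoxy-2-vinylbicyclo[2.2.2]oct-5-en-2-ol by anionic oxy-Cope rearrangement. An easily made bridged skeleton is rearranged into the target skeleton, and the enolate is trapped as the triflate in the same flask.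
3. Enabling feature: the cis fusion C4a–C8a (H-4a and the 8a-methyl on one face) together with the array C2=C3–C4–C4a–C5=C6, where C2 is a masked carbonyl carbon of ring B and C5=C6 is the masked enol form of the ring A ketone. This is the product pattern of a [3,3] shift that a bicyclo[2.2.2]octene can only deliver cis-fused.
4. The bridged carbinol comes from a bicyclo[2.2.2]octenone, made by an enantioselective endo Diels–Alder reaction of 1-methoxy-2,4-dimethylcyclohexa-1,3-diene (Birch reduction of 2,4-dimethylanisole) with (E)-4-(methoxymethoxy)but-2-enal, then oxidative deformylation. The adduct already holds C1 and C8a of the target.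
5. Ring order: ring A (the anisole carbocycle), then the temporary bicyclic bridge (Diels–Alder), then ring B (oxy-Cope, last ring of the skeleton, the bridge bond being cut in the same event). The coumarin is bought intact; a transient cyclopropane only delivers the second C5 methyl.

Key step: step 8

Remark: the target SMILES is read as the cis-fused (1R,4aS,8aS) decalin, with H-4a and the 8a-methyl on one face and the C1 aryloxymethyl group on the other; bicyclic precursors carry bicyclo[2.2.2]octane locants.

**Step 1**
Reactants: 1 2,4-dimethylanisole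
Product: 2 1-methoxy-2,4-dimethylcyclohexa-1,4-diene
Conditions: Li, liq. NH3, t-BuOH, THF, −78 → −33 °C
Reagents that add atoms: none
Why: Birch reduction, in which protonation at C3 and C6 keeps the methoxy and both methyl groups on sp2 carbons and should give the skipped enol ether diene without any stereocentre.

**Step 2**
Reactants: 2 1-methoxy-2,4-dimethylcyclohexa-1,4-diene
Product: 3 1-methoxy-2,4-dimethylcyclohexa-1,3-diene
Conditions: KOt-Bu (cat.), DMSO, rt
Reagents that add atoms: none
Why: base-mediated prototropic equilibration through the pentadienyl anion should favour the conjugated 1-methoxy-1,3-diene with the more substituted double bonds; residual 2 is inert in step 5 and is carried along.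

**Step 3**
Reactants: 4 (Z)-but-2-ene-1,4-diol
Product: 5 (Z)-4-(methoxymethoxy)but-2-en-1-ol
Conditions: MOMCl (1 equiv), i-Pr2NEt, CH2Cl2, 0 °C → rt, diol in excess
Reagents that add atoms: chloromethyl methyl ether, COCCl
Why: O-alkylation of one hydroxyl group to the MOM acetal, the excess of diol limiting double protection.

**Step 4**
Reactants: 5 (Z)-4-(methoxymethoxy)but-2-en-1-ol
Product: 6 (E)-4-(methoxymethoxy)but-2-enal
Conditions: pyridinium chlorochromate (C5H5NH[CrO3Cl]), CH2Cl2, rt
Reagents that add atoms: none
Why: chromate oxidation of the allylic alcohol, after which the first-formed (Z)-enal should isomerise under the mildly acidic conditions to the conjugated (E)-enal.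

**Step 5**
Reactants: 3 1-methoxy-2,4-dimethylcyclohexa-1,3-diene; 6 (E)-4-(methoxymethoxy)but-2-enal
Product: 7 (1R,2R,3R,4S)-1-methoxy-3-[(methoxymethoxy)methyl]-4,6-dimethylbicyclo[2.2.2]oct-5-ene-2-carbaldehyde
Conditions: (5S)-5-benzyl-2,2,3-trimethylimidazolidin-4-one hydrochloride (20 mol%), MeCN/H2O (95:5), −20 → 0 °C, 3 in excess
Reagents that add atoms: none
Why: Diels–Alder reaction under iminium-ion catalysis, in which the (E)-iminium ion of 6 should add endo with "ortho" regiochemistry (enal C2 to the methoxy-bearing diene terminus, enal C3 to the methyl-bearing terminus) while the benzyl group of the catalyst shields the Re face so that the diene bonds to the Si face at C2 and C3 of the enal; this sets C1, C3 and C4 and places the CH2OMOM group syn to the C7–C8 bridge (the C2 configuration is of no consequence).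

**Step 6**
Reactants: 7 (1R,2R,3R,4S)-1-methoxy-3-[(methoxymethoxy)methyl]-4,6-dimethylbicyclo[2.2.2]oct-5-ene-2-carbaldehyde
Product: 8 (1S,3R,4S)-1-methoxy-3-[(methoxymethoxy)methyl]-4,6-dimethylbicyclo[2.2.2]oct-5-en-2-one
Conditions: O2 (1 atm), Cu(OAc)2 (cat.), 2,2′-bipyridine, DABCO, DMF, 40 °C
Reagents that add atoms: dioxygen, O=O
Why: copper-catalysed aerobic oxidative deformylation of an α,α-disubstituted acetaldehyde, in which the enolate formed with DABCO is oxidised by divalent copper and O2 to an α-hydroperoxy aldehyde whose fragmentation should give the nor-ketone and formic acid without touching C1, C3 or C4.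

**Step 7**
Reactants: 8 (1S,3R,4S)-1-methoxy-3-[(methoxymethoxy)methyl]-4,6-dimethylbicyclo[2.2.2]oct-5-en-2-one
Product: 9 (1S,2S,3R,4S)-2-ethenyl-1-methoxy-3-[(methoxymethoxy)methyl]-4,6-dimethylbicyclo[2.2.2]oct-5-en-2-ol
Conditions: CH2=CHMgBr, THF, −78 → 0 °C; aq. NH4Cl
Reagents that add atoms: vinylmagnesium bromide, C=C[Mg]Br
Why: Grignard 1,2-addition, in which the nucleophile should approach C2 from the face of the C5=C6 bridge, anti to the C7–C8 ethano bridge and to the C3 substituent lying over it, which sets C2 with the vinyl group syn to the ring double bond as the rearrangement requires.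

**Step 8**
Reactants: 9 (1S,2S,3R,4S)-2-ethenyl-1-methoxy-3-[(methoxymethoxy)methyl]-4,6-dimethylbicyclo[2.2.2]oct-5-en-2-ol
Product: 12 (1R,4aS,8aS)-6-methoxy-1-[(methoxymethoxy)methyl]-5,8a-dimethyl-1,4,4a,7,8,8a-hexahydronaphthalen-2-yl trifluoromethanesulfonate, via potassium alkoxide 10 (not isolated), via potassium enolate 11 (not isolated)
Conditions: KH (3 equiv), 18-crown-6, THF, 0 °C → rt; then PhNTf2, −78 → 0 °C
Reagents that add atoms: N-phenylbis(trifluoromethanesulfonimide), O=S(=O)(N(c1ccccc1)S(=O)(=O)C(F)(F)F)C(F)(F)F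
Why: Deprotonation gives alkoxide 10, a 3-oxido-1,5-diene (CH2=CH–C2–C1–C6=C5 of the bicycle) held in a boat array, which should undergo the anionic oxy-Cope [3,3]-sigmatropic shift: the C1–C2 bridge bond breaks while the vinyl terminus bonds to C5, giving the cis-fused enolate 11 that PhNTf2 traps on oxygen as enol triflate 12. The closest known reaction type is the anionic oxy-Cope rearrangement of potassium 1-methoxy-2-vinylbicyclo[2.2.2]oct-5-en-2-olates to cis-fused methoxyoctalones, combined with O-sulfonylation of the resulting enolate by an N-aryl triflimide. Ring B is closed by this suprafacial six-centre C–C bond formation (new bond C4–C4a of the decalin, bicycle C5 becoming C4a), while ring A is the cyclohexene ring already present in the bicycle. The one new stereocentre, C4a, is controlled by the bicyclic framework: the vinyl group can reach C5 only from the face of the C2–C3 bridge, so H-4a ends cis to the 8a-methyl, and C1 and C8a are carried over unchanged. The step needs the [3,3] shift to win over a [1,3] shift or fragmentation, and needs O-trapping of the enolate before proton transfer (which would open β-loss of the MOM-oxy group); the syn arrangement of vinyl group and C5=C6 bond set in step 7, the strain of the bicycle, the crown-ether-separated ion pair and the cold in situ triflation should secure this.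

**Step 9**
Reactants: 12 (1R,4aS,8aS)-6-methoxy-1-[(methoxymethoxy)methyl]-5,8a-dimethyl-1,4,4a,7,8,8a-hexahydronaphthalen-2-yl trifluoromethanesulfonate
Product: 13 the 5,6-methano adduct of 12 (methoxycyclopropane, C5–CH2–C6 ring on the face of H-4a and the 8a-methyl)
Conditions: Et2Zn, CH2I2, CH2Cl2, 0 °C → rt
Reagents that add atoms: diiodomethane, ICI
Why: Simmons–Smith cyclopropanation by the electrophilic zinc carbenoid EtZnCH2I, which should select the electron-rich tetrasubstituted enol ether over the electron-poor enol triflate; addition is expected on the convex face, but both new centres are removed in step 10 and their configuration is immaterial.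

**Step 10**
Reactants: 13 the 5,6-methano adduct of 12
Product: 15 (1R,4aS,8aS)-1-(hydroxymethyl)-5,5,8a-trimethyl-6-oxo-1,4,4a,5,6,7,8,8a-octahydronaphthalen-2-yl trifluoromethanesulfonate, via keto MOM ether 14 (not isolated)
Conditions: 3 M aq. HCl, THF, 50 °C
Reagents that add atoms: water, O
Why: acid-mediated opening of the alkoxycyclopropane (protonation at the CH2 carbon, cleavage of its bond to the methoxy-bearing carbon, hydrolysis of the oxocarbenium ion) should turn the CH2 into the second C5 methyl and unveil the C6 ketone, while the same acid hydrolyses the MOM acetal; the enol triflate is stable to aqueous acid and no stereocentre is epimerisable.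

**Step 11**
Reactants: 15 (1R,4aS,8aS)-1-(hydroxymethyl)-5,5,8a-trimethyl-6-oxo-1,4,4a,5,6,7,8,8a-octahydronaphthalen-2-yl trifluoromethanesulfonate
Product: 16 (4aS,5R,8aS)-5-(hydroxymethyl)-1,1,4a,6-tetramethyl-3,4,4a,5,8,8a-hexahydronaphthalen-2(1H)-one
Conditions: Me4Sn, Pd(PPh3)4 (5 mol%), LiCl, THF, 65 °C
Reagents that add atoms: tetramethylstannane, C[Sn](C)(C)C
Why: Stille coupling, in which oxidative addition of zerovalent palladium into the C–OTf bond, methyl transfer from tin and reductive elimination should give the trisubstituted ring B alkene regiospecifically, the ketone and the free hydroxyl being tolerated.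

**Step 12**
Reactants: 16 (4aS,5R,8aS)-5-(hydroxymethyl)-1,1,4a,6-tetramethyl-3,4,4a,5,8,8a-hexahydronaphthalen-2(1H)-one; 17 umbelliferone (7-hydroxy-2H-chromen-2-one)
Product: 18 7-{[(1R,4aS,8aS)-2,5,5,8a-tetramethyl-6-oxo-1,4,4a,5,6,7,8,8a-octahydronaphthalen-1-yl]methoxy}-2H-chromen-2-one
Conditions: PPh3, diisopropyl azodicarboxylate (DIAD), THF, 0 °C → rt
Reagents that add atoms: none
Why: Mitsunobu reaction, in which the primary alcohol is activated as its alkoxyphosphonium ion and displaced at CH2 by the phenoxide of 17 (no stereocentre involved) under neutral conditions that should spare the ketone, the alkene and the lactone.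

**Compound list**

1 | 2,4-dimethylanisole | COc1ccc(C)cc1C | starting material
2 | 1-methoxy-2,4-dimethylcyclohexa-1,4-diene | COC1=C(C)CC(C)=CC1 | intermediate
3 | 1-methoxy-2,4-dimethylcyclohexa-1,3-diene | COC1=C(C)C=C(C)CC1 | intermediate
4 | (Z)-but-2-ene-1,4-diol | OC/C=C\CO | starting material
5 | (Z)-4-(methoxymethoxy)but-2-en-1-ol | COCOC/C=C\CO | intermediate
6 | (E)-4-(methoxymethoxy)but-2-enal | COCOC/C=C/C=O | intermediate
7 | (1R,2R,3R,4S)-1-methoxy-3-[(methoxymethoxy)methyl]-4,6-dimethylbicyclo[2.2.2]oct-5-ene-2-carbaldehyde | CO[C@@]12CC[C@@](C)(C=C1C)[C@H](COCOC)[C@H]2C=O | intermediate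
8 | (1S,3R,4S)-1-methoxy-3-[(methoxymethoxy)methyl]-4,6-dimethylbicyclo[2.2.2]oct-5-en-2-one | CO[C@@]12CC[C@@](C)(C=C1C)[C@H](COCOC)C2=O | intermediate
9 | (1S,2S,3R,4S)-2-ethenyl-1-methoxy-3-[(methoxymethoxy)methyl]-4,6-dimethylbicyclo[2.2.2]oct-5-en-2-ol | CO[C@@]12CC[C@@](C)(C=C1C)[C@H](COCOC)[C@@]2(O)C=C | intermediate
10 | potassium (1S,2S,3R,4S)-2-ethenyl-1-methoxy-3-[(methoxymethoxy)methyl]-4,6-dimethylbicyclo[2.2.2]oct-5-en-2-olate (formed in the flask) | CO[C@@]12CC[C@@](C)(C=C1C)[C@H](COCOC)[C@@]2([O-])C=C.[K+] | intermediate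
11 | potassium (1R,4aS,8aS)-6-methoxy-1-[(methoxymethoxy)methyl]-5,8a-dimethyl-1,4,4a,7,8,8a-hexahydronaphthalen-2-olate (formed in the flask) | [K+].[O-]C1=CC[C@@H]2C(C)=C(OC)CC[C@]2(C)[C@@H]1COCOC | intermediate
12 | (1R,4aS,8aS)-6-methoxy-1-[(methoxymethoxy)methyl]-5,8a-dimethyl-1,4,4a,7,8,8a-hexahydronaphthalen-2-yl trifluoromethanesulfonate | FC(F)(F)S(=O)(=O)OC1=CC[C@@H]2C(C)=C(OC)CC[C@]2(C)[C@@H]1COCOC | intermediate
13 | 5,6-methano adduct of 12 (methoxycyclopropane; C5–CH2–C6 ring on the face of H-4a and the 8a-methyl) | FC(F)(F)S(=O)(=O)OC1=CC[C@@H]2[C@@]3(C)C[C@@]3(OC)CC[C@]2(C)[C@@H]1COCOC | intermediate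
14 | (1R,4aS,8aS)-1-[(methoxymethoxy)methyl]-5,5,8a-trimethyl-6-oxo-1,4,4a,5,6,7,8,8a-octahydronaphthalen-2-yl trifluoromethanesulfonate (formed in the flask) | FC(F)(F)S(=O)(=O)OC1=CC[C@@H]2C(C)(C)C(=O)CC[C@]2(C)[C@@H]1COCOC | intermediate
15 | (1R,4aS,8aS)-1-(hydroxymethyl)-5,5,8a-trimethyl-6-oxo-1,4,4a,5,6,7,8,8a-octahydronaphthalen-2-yl trifluoromethanesulfonate | FC(F)(F)S(=O)(=O)OC1=CC[C@@H]2C(C)(C)C(=O)CC[C@]2(C)[C@@H]1CO | intermediate
16 | (4aS,5R,8aS)-5-(hydroxymethyl)-1,1,4a,6-tetramethyl-3,4,4a,5,8,8a-hexahydronaphthalen-2(1H)-one | CC1=CC[C@@H]2C(C)(C)C(=O)CC[C@]2(C)[C@@H]1CO | intermediate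
17 | umbelliferone (7-hydroxy-2H-chromen-2-one) | O=c1ccc2ccc(O)cc2o1 | starting material
18 | 7-{[(1R,4aS,8aS)-2,5,5,8a-tetramethyl-6-oxo-1,4,4a,5,6,7,8,8a-octahydronaphthalen-1-yl]methoxy}-2H-chromen-2-one | CC1=CC[C@@H]2C(C)(C)C(=O)CC[C@]2(C)[C@@H]1COc1ccc2ccc(=O)oc2c1 | target

**Step count**

Total steps: 12. Longest linear sequence: 10 steps (steps 1, 2, 5, 6, 7, 8, 9, 10, 11, 12, from 1).

**Steps most likely to fail**

Step 5 (enantioselective Diels–Alder reaction). What may go wrong: hydrolysis of the dienyl methyl ether under the aqueous acidic catalysis, interception of an open Michael-type oxocarbenium stage by water before the second bond closes, or slow bond formation at the fully substituted diene terminus with loss of endo and facial control. The fallback sets out from 6 and 3 and comes back at 7, replacing catalysis by a stoichiometric auxiliary under anhydrous Lewis acid promotion. Enal 6 is oxidised (NaClO2, NaH2PO4, 2-methylbut-2-ene, t-BuOH/H2O) to (E)-4-(methoxymethoxy)but-2-enoic acid F1. This is converted with pivaloyl chloride and Et3N into the mixed pivalic anhydride F2 and N-acylated with the lithium salt (n-BuLi) of (S)-4-benzyloxazolidin-2-one to give the imide F3. The Et2AlCl-promoted Diels–Alder reaction of F3 with diene 3 (CH2Cl2, −78 → −30 °C) runs through the chelated s-cis acyl imide, whose benzyl group blocks one face. Endo addition to the open Si face of the α-carbon should give the adduct F4 with the same configuration at C1, C3 and C4 as 7. LiBH4 (THF, MeOH) removes the auxiliary to give the primary alcohol F5, and Dess–Martin oxidation returns to aldehyde 7.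

Step 6 (oxidative deformylation). What may go wrong: slow enolisation of the hindered tertiary aldehyde, and over-oxygenation of the product ketone at C3 with epimerisation or β-loss of the MOM-oxy group. The fallback sets out from 7 and comes back at 8, replacing the aerobic copper chemistry by oxidative decarboxylation. Aldehyde 7 is oxidised (NaClO2, NaH2PO4, 2-methylbut-2-ene) to the carboxylic acid F6. Its dianion (LiN(i-Pr)2, 2.2 equiv, THF) is oxygenated with O2 at −78 °C to the α-hydroperoxy acid F7. On treatment with N,N-dimethylformamide dimethyl acetal, F7 should lose CO2 and water to give ketone 8.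

Step 8 (anionic oxy-Cope rearrangement with in situ triflation). What may go wrong: proton transfer within the enolate before O-sulfonylation followed by β-elimination of the MOM-oxy group, or a competing [1,3] shift or fragmentation of the alkoxide under the strongly basic conditions. The fallback sets out from 9 and comes back at 11, using a neutral thermal rearrangement. Carbinol 9 is silylated (Me3SiOTf, Et3N, CH2Cl2) to the trimethylsilyl ether F8. Heating F8 in degassed o-dichlorobenzene at about 200 °C in a sealed tube should effect the siloxy-Cope rearrangement to the trimethylsilyl enol ether F9. KOt-Bu in THF at −78 °C then cleaves the O–Si bond to give potassium enolate 11, which is triflated cold with PhNTf2 as in step 8 to give 12.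

**Further compounds**

F1 | step 5 | (E)-4-(methoxymethoxy)but-2-enoic acid | COCOC/C=C/C(=O)O
F2 | step 5 | (E)-4-(methoxymethoxy)but-2-enoic pivalic anhydride | COCOC/C=C/C(=O)OC(=O)C(C)(C)C
F3 | step 5 | (S)-4-benzyl-3-[(E)-4-(methoxymethoxy)but-2-enoyl]oxazolidin-2-one | COCOC/C=C/C(=O)N1[C@@H](Cc2ccccc2)COC1=O
F4 | step 5 | (S)-4-benzyl-3-{[(1R,2R,3R,4S)-1-methoxy-3-[(methoxymethoxy)methyl]-4,6-dimethylbicyclo[2.2.2]oct-5-en-2-yl]carbonyl}oxazolidin-2-one | CO[C@@]12CC[C@@](C)(C=C1C)[C@H](COCOC)[C@H]2C(=O)N1[C@@H](Cc2ccccc2)COC1=O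
F5 | step 5 | [(1R,2S,3R,4S)-1-methoxy-3-[(methoxymethoxy)methyl]-4,6-dimethylbicyclo[2.2.2]oct-5-en-2-yl]methanol | CO[C@@]12CC[C@@](C)(C=C1C)[C@H](COCOC)[C@H]2CO
F6 | step 6 | (1R,2R,3R,4S)-1-methoxy-3-[(methoxymethoxy)methyl]-4,6-dimethylbicyclo[2.2.2]oct-5-ene-2-carboxylic acid | CO[C@@]12CC[C@@](C)(C=C1C)[C@H](COCOC)[C@H]2C(=O)O
F7 | step 6 | 2-hydroperoxy derivative of F6 (hydroperoxy group on the face of the C5=C6 bridge) | CO[C@@]12CC[C@@](C)(C=C1C)[C@H](COCOC)[C@]2(OO)C(=O)O
F8 | step 8 | {[(1S,2S,3R,4S)-2-ethenyl-1-methoxy-3-[(methoxymethoxy)methyl]-4,6-dimethylbicyclo[2.2.2]oct-5-en-2-yl]oxy}(trimethyl)silane | CO[C@@]12CC[C@@](C)(C=C1C)[C@H](COCOC)[C@@]2(O[Si](C)(C)C)C=C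
F9 | step 8 | {[(1R,4aS,8aS)-6-methoxy-1-[(methoxymethoxy)methyl]-5,8a-dimethyl-1,4,4a,7,8,8a-hexahydronaphthalen-2-yl]oxy}(trimethyl)silane | C[Si](C)(C)OC1=CC[C@@H]2C(C)=C(OC)CC[C@]2(C)[C@@H]1COCOC
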